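**Retrosynthetic overview**
1. Eremophilane numbering is used (ring A: C1–C5 and C10; ring B: C5–C10; β = face of the C5 methyl group). The C3 ester and C2 alcohol are disconnected last, as a trans-diaxial opening of a 2α,3α-epoxide by (2E,4E,6S)-6-methylocta-2,4-dienoic acid; the C7 hydroxyl comes from a C7 bromide (borylation, then oxidation).
2. Ring B is made last and not at its final size. The cyclopentenone C5–C6–C8–C9–C10 is expanded by one carbon: C7 enters as a dibromocarbene carbon between C6 and C8 (silyl dienol ether → gem-dibromocyclopropane → strain-driven electrocyclic opening → 7-bromo-6,9-dien-8-one).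
3. Enabling feature: in ring B, C7 is the only sp2 carbon that carries a heteroatom, and it lies between C6 and the C8 carbonyl. C5 is quaternary, so the 2-halo-cyclohexa-2,5-dienone left by the opening cannot tautomerise to a phenol.
4. Ring A and the five-membered ring are closed together by an intramolecular Pauson–Khand reaction of a 1,7-enyne. A temporary cis-2α,3α-diol on the tether controls the quaternary C5 and is later excised (Corey–Winter) to leave the C2=C3 alkene for the epoxide.
5. The enyne comes from 2-methylbut-2-ene and ethyl glyoxylate (asymmetric ene reaction; C3, C4) and an allenylboronate (C2). Order of ring formation: ring A plus cyclopentenone (step 5), then ring B by expansion (step 6).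

Key step: step 6

Remark: the enantiomers of BINOL, of the phosphoric acid and of the cobalt–salen catalyst are assigned by analogy and would be confirmed on the first intermediates; the target is treated as the C7-enol (diosphenol) tautomer of the C7,C8-dione.

**Route**

Step 1
Reactants: 1 2-methylbut-2-ene; 2 ethyl glyoxylate
Product: 3 ethyl (2S,3R)-2-hydroxy-3,4-dimethylpent-4-enoate
Conditions: (S)-BINOL (10 mol %), Ti(OiPr)2Br2 (10 mol %), 4 Å MS, CH2Cl2, −30 °C
Reagents that add atoms: none
Why: Titanium–BINOL-catalysed glyoxylate-ene (carbonyl-ene) reaction: the aldehyde carbon bonds to the less substituted alkene carbon of 1 while a hydrogen of a geminal methyl group shifts, the catalyst fixing the carbinol centre as 2S and, through the syn preference of this catalyst class with trisubstituted alkenes, the methyl-bearing centre as 3R (C3 and C4 of the target skeleton).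

Step 2
Reactants: 3 ethyl (2S,3R)-2-hydroxy-3,4-dimethylpent-4-enoate
Product: 4 ethyl (2S,3R)-2-[(tert-butyldimethylsilyl)oxy]-3,4-dimethylpent-4-enoate
Conditions: TBSCl, imidazole, DMF, 23 °C
Reagents that add atoms: tert-butyldimethylsilyl chloride CC(C)(C)[Si](C)(C)Cl
Why: Silylation of a secondary alcohol with a silyl chloride and imidazole, which touches no stereocentre and gives the non-chelating α-substituent needed for step 4.

Step 3
Reactants: 4 ethyl (2S,3R)-2-[(tert-butyldimethylsilyl)oxy]-3,4-dimethylpent-4-enoate
Product: 5 (2S,3R)-2-[(tert-butyldimethylsilyl)oxy]-3,4-dimethylpent-4-enal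
Conditions: DIBAL-H (iBu2AlH), CH2Cl2, −78 °C; aq. sodium potassium tartrate (KNaC4H4O6)
Reagents that add atoms: none
Why: Half-reduction of the ester by DIBAL-H at −78 °C: the tetrahedral aluminium hemiacetal is stable at this temperature and releases the aldehyde only on work-up, so over-reduction and epimerisation of C2 are avoided.

Step 4
Reactants: 5 (2S,3R)-2-[(tert-butyldimethylsilyl)oxy]-3,4-dimethylpent-4-enal; 6 allenylboronic acid pinacol ester
Product: 7 (4R,5S,6R)-5-[(tert-butyldimethylsilyl)oxy]-6,7-dimethyloct-7-en-1-yn-4-ol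
Conditions: 3,3′-bis(2,4,6-triisopropylphenyl)-1,1′-binaphthyl-2,2′-diyl hydrogen phosphate (TRIP, 5 mol %, enantiomer matched to Felkin–Anh addition), 4 Å MS, toluene, −20 °C
Reagents that add atoms: none
Why: Brønsted-acid-catalysed propargylation of an aldehyde with an allenylboronate through a closed six-membered SE2′ transition state, the new carbinol centre being set anti to the α-silyloxy group by polar Felkin–Anh control reinforced by the matched catalyst (this gives the erythro, later cis, C2/C3 diol pattern).

Step 5
Reactants: 7 (4R,5S,6R)-5-[(tert-butyldimethylsilyl)oxy]-6,7-dimethyloct-7-en-1-yn-4-ol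
Product: 8 (5R,6S,7R,7aR)-6-[(tert-butyldimethylsilyl)oxy]-5-hydroxy-7,7a-dimethyl-1,4,5,6,7,7a-hexahydro-2H-inden-2-one
Conditions: Co2(CO)8 (20 mol %), tetramethylthiourea (60 mol %), CO (1 atm), toluene, 70 °C
Reagents that add atoms: carbon monoxide [C-]#[O+]
Why: Catalytic intramolecular Pauson–Khand [2+2+1] cycloaddition closes ring A and the cyclopentenone in one operation, and the quaternary C5 is set in a chair-like tether in which the large C3 silyl ether and the C4 methyl group are equatorial (only the small C2 hydroxyl axial), which puts the new C5 methyl group axial and cis to the C4 methyl group, whereas the C5 epimer would need both groups axial and a syn-diaxial OSi/CH3 contact.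

Step 6
Reactants: 8 (5R,6S,7R,7aR)-6-[(tert-butyldimethylsilyl)oxy]-5-hydroxy-7,7a-dimethyl-1,4,5,6,7,7a-hexahydro-2H-inden-2-one
Product: 11 7-bromo-3α-[(tert-butyldimethylsilyl)oxy]-2α-[(trimethylsilyl)oxy]-11,12,13-trinoreremophila-6,9-dien-8-one, via bis-silyl dienol ether 9 (not isolated), via gem-dibromocyclopropane 10 (not isolated)
Conditions: LDA (LiN(iPr)2, 2.3 equiv), Me3SiCl (2.6 equiv), THF, −78 °C; pentane, filtration; CHBr3 (1.3 equiv), KOtBu (1.3 equiv), pentane, −30 → 20 °C; aq. NaHCO3
Reagents that add atoms: chlorotrimethylsilane C[Si](C)(C)Cl; bromoform BrC(Br)Br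
Why: Kinetic α′-deprotonation at C6 with internal silyl quench gives the cross-conjugated 2-silyloxy-cyclopentadiene 9 (the C2 alkoxide is silylated at the same time), dibromocarbene adds to its electron-rich enol-ether bond C6=C8 to give the 6,6-dibromobicyclo[3.1.0]hexene 10, and relief of cyclopropane strain drives the disrotatory two-electron electrocyclic cleavage of the shared C6–C8 bond with loss of the endo bromide, the siloxy-stabilised cyclohexenyl cation then losing Me3Si+ to leave the 2-bromo-cyclohexa-2,5-dienone. The closest known reaction is the one-carbon ring expansion of cyclic silyl enol ethers and 2-silyloxy-1,3-dienes to α-halo enones with dihalocarbenes. The only ring closed is the transient cyclopropane (concerted [2+1] cheletropic addition); ring B is not closed by a cyclisation but grows from five to six members when the internal cyclopropane bond breaks, C7 being the inserted carbon. No new stereocentre survives, because C6 and C8 return to sp2 whichever face the carbene takes, and C2–C5 are not touched. The step needs enolisation towards C6 and not towards C1, which kinetic control (LDA at −78 °C with Me3SiCl present) secures, and carbene attack on C6=C8 and not on C9=C10, which the oxygen donor on C8 and the large HOMO coefficient at C6 secure. The quaternary C5 keeps the product from tautomerising to a phenol.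

Step 7
Reactants: 11 7-bromo-3α-[(tert-butyldimethylsilyl)oxy]-2α-[(trimethylsilyl)oxy]-11,12,13-trinoreremophila-6,9-dien-8-one
Product: 12 7-bromo-2α,3α-dihydroxy-11,12,13-trinoreremophila-6,9-dien-8-one
Conditions: HF·pyridine, pyridine, THF, 0 → 23 °C
Reagents that add atoms: none
Why: Fluoride-induced cleavage of both silyl ethers with buffered HF·pyridine, a non-basic desilylation that avoids β-elimination of the C2 oxygen from the C1-acidic dienone.

Step 8
Reactants: 12 7-bromo-2α,3α-dihydroxy-11,12,13-trinoreremophila-6,9-dien-8-one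
Product: 13 7-bromo-11,12,13-trinoreremophila-6,9-dien-8-one 2α,3α-diyl thiocarbonate
Conditions: 1,1′-thiocarbonyldiimidazole, THF, 65 °C
Reagents that add atoms: 1,1′-thiocarbonyldiimidazole S=C(n1ccnc1)n1ccnc1
Why: First half of the Corey–Winter olefination: the cis-2α,3α-diol (axial/equatorial) closes a five-membered cyclic thiocarbonate with thiocarbonyldiimidazole without a change at any stereocentre.

Step 9
Reactants: 13 7-bromo-11,12,13-trinoreremophila-6,9-dien-8-one 2α,3α-diyl thiocarbonate
Product: 14 7-bromo-11,12,13-trinoreremophila-2,6,9-trien-8-one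
Conditions: 1,3-dimethyl-2-phenyl-1,3,2-diazaphospholidine (3 equiv), THF, 40 °C
Reagents that add atoms: none
Why: Corey–Winter olefination in its mild diazaphospholidine variant: the thiophilic phosphorus reagent removes sulfur and the resulting 1,3-dioxolan-2-ylidene loses CO2 in a stereospecific syn elimination, which the cis-fused thiocarbonate allows and which places the alkene unambiguously between C2 and C3.

Step 10
Reactants: 14 7-bromo-11,12,13-trinoreremophila-2,6,9-trien-8-one
Product: 15 7-bromo-2α,3α-epoxy-11,12,13-trinoreremophila-6,9-dien-8-one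
Conditions: mCPBA, NaHCO3, CH2Cl2, 0 °C
Reagents that add atoms: 3-chloroperoxybenzoic acid OOC(=O)c1cccc(Cl)c1
Why: Prilezhaev epoxidation: the peracid reacts only with the isolated C2=C3 alkene (both dienone double bonds are deactivated by the carbonyl group and by bromine) and approaches from the α face, anti to the axial C5 methyl group and the C4 methyl group, as in the α-selective epoxidation of 2-ene steroids.

Step 11
Reactants: 16 (S)-2-methylbutan-1-ol
Product: 17 (S)-2-methylbutanal
Conditions: TEMPO (10 mol %), PhI(OAc)2, CH2Cl2, 23 °C; used as a solution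
Reagents that add atoms: none
Why: TEMPO-catalysed oxidation of a primary alcohol with a hypervalent iodine co-oxidant stops at the aldehyde under neutral conditions, so the α-stereocentre is not epimerised.

Step 12
Reactants: 17 (S)-2-methylbutanal; 18 triethyl 4-phosphonocrotonate
Product: 19 ethyl (2E,4E,6S)-6-methylocta-2,4-dienoate
Conditions: LiHMDS (LiN(SiMe3)2), THF, −78 → 0 °C
Reagents that add atoms: none
Why: Vinylogous Horner–Wadsworth–Emmons olefination of the stabilised phosphonate anion gives the (2E,4E)-dienoate, and addition of the aldehyde to the preformed anion at −78 °C keeps the 6S centre intact.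

Step 13
Reactants: 19 ethyl (2E,4E,6S)-6-methylocta-2,4-dienoate
Product: 20 (2E,4E,6S)-6-methylocta-2,4-dienoic acid
Conditions: LiOH, THF/MeOH/H2O, 23 °C; then 1 M HCl
Reagents that add atoms: lithium hydroxide [Li+].[OH-]
Why: Saponification of the ethyl ester with hydroxide followed by acidification, which affects neither the diene geometry nor the remote stereocentre.

Step 14
Reactants: 15 7-bromo-2α,3α-epoxy-11,12,13-trinoreremophila-6,9-dien-8-one; 20 (2E,4E,6S)-6-methylocta-2,4-dienoic acid
Product: 21 7-bromo-2α-hydroxy-8-oxo-11,12,13-trinoreremophila-6,9-dien-3β-yl (2E,4E,6S)-6-methylocta-2,4-dienoate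
Conditions: Co(salen) [N,N′-bis(3,5-di-tert-butylsalicylidene)-1,2-cyclohexanediaminatocobalt, C36H52CoN2O2, divalent cobalt, matched enantiomer, oxidised in air to trivalent cobalt] (5 mol %), iPr2NEt, t-BuOMe, 23 °C
Reagents that add atoms: none
Why: Cobalt–salen-catalysed ring opening of an epoxide by a carboxylic acid: trans-diaxial (Fürst–Plattner) opening of the 2α,3α-epoxide in the chair that keeps the C5 methyl group axial directs the carboxylate to C3 from the β face, which inverts C3 to the 3β-ester and leaves C2 as the 2α-alcohol, and the diaxial product cannot undergo acyl migration.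

Step 15
Reactants: 21 7-bromo-2α-hydroxy-8-oxo-11,12,13-trinoreremophila-6,9-dien-3β-yl (2E,4E,6S)-6-methylocta-2,4-dienoate
Product: 23 septeremophilane G (target), via alkenyl pinacol boronate 22 (not isolated)
Conditions: B2pin2, PdCl2(dppf) (5 mol %), KOAc, 1,4-dioxane, 80 °C; then Me3NO, 23 °C; aq. NH4Cl
Reagents that add atoms: bis(pinacolato)diboron CC1(C)OB(OC1(C)C)B1OC(C)(C)C(C)(C)O1 (its boron is carried only by 22); trimethylamine N-oxide C[N+](C)(C)[O-]
Why: Miyaura borylation of the alkenyl bromide followed in the same flask by amine N-oxide oxidation of the C–B bond (1,2-shift from boron to oxygen at the same sp2 carbon) gives the C7 enol, i.e. the diosphenol, a peroxide-free oxidant being chosen because 1,2-diones are cleaved by peroxides.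

**Compound list**
1 | 2-methylbut-2-ene | CC=C(C)C | starting material
2 | ethyl glyoxylate | CCOC(=O)C=O | starting material
3 | ethyl (2S,3R)-2-hydroxy-3,4-dimethylpent-4-enoate | CCOC(=O)[C@@H](O)[C@H](C)C(C)=C | intermediate
4 | ethyl (2S,3R)-2-[(tert-butyldimethylsilyl)oxy]-3,4-dimethylpent-4-enoate | CCOC(=O)[C@@H](O[Si](C)(C)C(C)(C)C)[C@H](C)C(C)=C | intermediate
5 | (2S,3R)-2-[(tert-butyldimethylsilyl)oxy]-3,4-dimethylpent-4-enal | O=C[C@@H](O[Si](C)(C)C(C)(C)C)[C@H](C)C(C)=C | intermediate
6 | allenylboronic acid pinacol ester (4,4,5,5-tetramethyl-2-(propa-1,2-dienyl)-1,3,2-dioxaborolane) | C=C=CB1OC(C)(C)C(C)(C)O1 | starting material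
7 | (4R,5S,6R)-5-[(tert-butyldimethylsilyl)oxy]-6,7-dimethyloct-7-en-1-yn-4-ol | C#CC[C@@H](O)[C@@H](O[Si](C)(C)C(C)(C)C)[C@H](C)C(C)=C | intermediate
8 | (5R,6S,7R,7aR)-6-[(tert-butyldimethylsilyl)oxy]-5-hydroxy-7,7a-dimethyl-1,4,5,6,7,7a-hexahydro-2H-inden-2-one (2α-OH, 3α-OTBS, 4β,5β-dimethyl) | CC(C)(C)[Si](C)(C)O[C@@H]1[C@H](O)CC2=CC(=O)C[C@]2(C)[C@H]1C | intermediate
9 | bis-silyl dienol ether of 8: C8–OSiMe3 with C6=C8 and C9=C10 double bonds, C2–OSiMe3, C3–OTBS | CC(C)(C)[Si](C)(C)O[C@@H]1[C@H](O[Si](C)(C)C)CC2=CC(O[Si](C)(C)C)=C[C@]2(C)[C@H]1C | intermediate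
10 | gem-dibromocyclopropane: CBr2 (C7) bridging C6 and C8 of 9, either cyclopropane face | CC(C)(C)[Si](C)(C)O[C@@H]1[C@H](O[Si](C)(C)C)CC2=CC3(O[Si](C)(C)C)C(Br)(Br)C3[C@]2(C)[C@H]1C | intermediate
11 | 7-bromo-3α-[(tert-butyldimethylsilyl)oxy]-2α-[(trimethylsilyl)oxy]-11,12,13-trinoreremophila-6,9-dien-8-one | CC(C)(C)[Si](C)(C)O[C@@H]1[C@H](O[Si](C)(C)C)CC2=CC(=O)C(Br)=C[C@]2(C)[C@H]1C | intermediate
12 | 7-bromo-2α,3α-dihydroxy-11,12,13-trinoreremophila-6,9-dien-8-one | O[C@@H]1[C@H](O)CC2=CC(=O)C(Br)=C[C@]2(C)[C@H]1C | intermediate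
13 | cyclic 2α,3α-thiocarbonate of 12 | S=C3O[C@@H]1[C@H](O3)CC2=CC(=O)C(Br)=C[C@]2(C)[C@H]1C | intermediate
14 | 7-bromo-11,12,13-trinoreremophila-2,6,9-trien-8-one (4β,5β-dimethyl) | C1=CCC2=CC(=O)C(Br)=C[C@]2(C)[C@H]1C | intermediate
15 | 7-bromo-2α,3α-epoxy-11,12,13-trinoreremophila-6,9-dien-8-one | O1[C@@H]2[C@H]1CC3=CC(=O)C(Br)=C[C@]3(C)[C@H]2C | intermediate
16 | (S)-2-methylbutan-1-ol | CC[C@H](C)CO | starting material
17 | (S)-2-methylbutanal | CC[C@H](C)C=O | intermediate
18 | triethyl 4-phosphonocrotonate | CCOC(=O)/C=C/CP(=O)(OCC)OCC | starting material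
19 | ethyl (2E,4E,6S)-6-methylocta-2,4-dienoate | CC[C@H](C)/C=C/C=C/C(=O)OCC | intermediate
20 | (2E,4E,6S)-6-methylocta-2,4-dienoic acid | CC[C@H](C)/C=C/C=C/C(=O)O | intermediate
21 | 7-bromo-2α-hydroxy-8-oxo-11,12,13-trinoreremophila-6,9-dien-3β-yl (2E,4E,6S)-6-methylocta-2,4-dienoate | CC[C@H](C)/C=C/C=C/C(=O)O[C@H]1[C@H](O)CC2=CC(=O)C(Br)=C[C@]2(C)[C@H]1C | intermediate
22 | 7-(4,4,5,5-tetramethyl-1,3,2-dioxaborolan-2-yl) analogue of 21 | CC[C@H](C)/C=C/C=C/C(=O)O[C@H]1[C@H](O)CC2=CC(=O)C(B3OC(C)(C)C(C)(C)O3)=C[C@]2(C)[C@H]1C | intermediate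
23 | septeremophilane G, (4aS,5R,6R,7R)-3,7-dihydroxy-4a,5-dimethyl-2-oxo-2,4a,5,6,7,8-hexahydronaphthalen-6-yl (2E,4E,6S)-6-methylocta-2,4-dienoate | CC[C@H](C)/C=C/C=C/C(=O)O[C@H]1[C@H](O)CC2=CC(=O)C(O)=C[C@]2(C)[C@H]1C | target

**Step count**
Total step count: 15. Longest linear sequence: 12 steps (steps 1–10, 14 and 15); the acid 20 is made in 3 steps (11–13).

**Steps most likely to fail**

Step 15. On the fully functionalised ester the alkenylpalladium intermediate may be reduced (protodebromination), the α-boryl dienone may decompose before it is oxidised, or the freshly formed enol may be over-oxidised. The fallback sets out from 21 and forms the C7–O bond directly: palladium-catalysed C–O coupling with 2-(trimethylsilyl)ethanol (Pd2(dba)3, zerovalent palladium, tBuBrettPhos, Cs2CO3, toluene, 60 °C) should give the 2-(trimethylsilyl)ethyl enol ether F1. Fluoride (Bu4NF buffered with AcOH, THF) then cleaves the silylethyl group with loss of ethene, and the route is rejoined at 23.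

Step 14. Axial attack of the weakly nucleophilic carboxylate at the hindered C3 may be slow, which leaves time for base-induced opening of the epoxide from C1 (β-elimination towards the dienone) or for attack at C2. The fallback sets out from 15 and separates C–O bond formation from acylation. Acid-catalysed hydrolysis (HClO4, THF/H2O), again trans-diaxial, should give the 2α,3β-diol F2. Selective silylation of the less hindered 2α-hydroxyl (Et3SiCl, imidazole, −40 °C) gives the 2α-triethylsilyl ether F3. Steglich esterification of the 3β-hydroxyl with 20 (EDC·HCl, DMAP, CH2Cl2) gives the silylated ester F4, and HF·pyridine brings the route back at 21.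

Step 9. The trivalent phosphorus reagent may attack the bromo-dienone (halophilic or conjugate addition), and base-induced loss of the thiocarbonate from C1 may compete with desulfurisation. The fallback sets out from 12 and avoids both sulfur and phosphorus: triethyl orthoformate with pyridinium p-toluenesulfonate gives the cyclic orthoformate F5, and heating in acetic anhydride at 140 °C (Eastwood olefination, syn elimination with loss of CO2) returns to the route at 14.

Further compounds
F1 | step 15 | 2-(trimethylsilyl)ethyl enol ether of 23 (C7–OCH2CH2SiMe3) | CC[C@H](C)/C=C/C=C/C(=O)O[C@H]1[C@H](O)CC2=CC(=O)C(OCC[Si](C)(C)C)=C[C@]2(C)[C@H]1C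
F2 | step 14 | 7-bromo-2α,3β-dihydroxy-11,12,13-trinoreremophila-6,9-dien-8-one | O[C@H]1[C@H](O)CC2=CC(=O)C(Br)=C[C@]2(C)[C@H]1C
F3 | step 14 | 7-bromo-3β-hydroxy-2α-[(triethylsilyl)oxy]-11,12,13-trinoreremophila-6,9-dien-8-one | O[C@H]1[C@H](O[Si](CC)(CC)CC)CC2=CC(=O)C(Br)=C[C@]2(C)[C@H]1C
F4 | step 14 | 2α-triethylsilyl ether of 21 | CC[C@H](C)/C=C/C=C/C(=O)O[C@H]1[C@H](O[Si](CC)(CC)CC)CC2=CC(=O)C(Br)=C[C@]2(C)[C@H]1C
F5 | step 9 | cyclic orthoformate (2-ethoxy-1,3-dioxolane) of diol 12 | CCOC3O[C@@H]1[C@H](O3)CC2=CC(=O)C(Br)=C[C@]2(C)[C@H]1C
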